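(The data come from a simulation on assumed constants; the scatter is artificial.)

Hold the plateau of each earlier run against its charge of coupling partner before adopting any picture of the reaction.

| flask | substrate | coupling partner | remark | time |
|---|---|---|---|---|
| delta | 0.050 M | 0.045 M | run made earlier |  |
| theta | 0.050 M | 0.022 M | run made earlier |  |
| ochre | 0.050 M | 0.0450 M (fed, over 12.0 min) | a stirred flask in which coupling partner is dosed at a steady rate over 12.0 min without added volume, worked up at 15 min | 15 min |
| grey | 0.050 M | 0.0450 M | a single well-mixed tank run continuously and read at steady state, 15 min in it on average |  |
| amber | 0.050 M | 0.0450 M | everything together in a closed stirred flask, run for 15 min | 15 min |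
| green | 0.050 M | 0.0450 M | a tube with plug flow, the mixed feed as stated, residence time 15 min | 15 min |

| run | time / min | target / % |
|---|---|---|
| delta | 2.50 | 22 |
| delta | 5.00 | 21 |
| delta | 8.00 | 23 |
| delta | 10.0 | 21 |
| delta | 12.0 | 18 |
| delta | 15.0 | 21 |
| theta | 0.333 | 4 |
| theta | 0.833 | 10 |
| theta | 1.50 | 9 |
| theta | 2.50 | 13 |
| theta | 3.00 | 14 |
| theta | 5.00 | 13 |

(scatter of a reading: 1.5 percentage points)

- the stated concentrations are those of everything mixed, before any reaction; amounts are the same in each set-up
- the numbers in the tables scatter with a standard deviation of 1.5 percentage points
- the feed brings no volume worth counting
- the earlier runs were made in a closed, stirred flask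
- a reading or a percentage of target counts all its forms, free or not

- the set-up with the highest amount of target at the outlet or at the end, in percent of the substrate put in ("none" if the first two lie within 2 percentage points) (ochre / grey / amber / green / none)
- amount of target at the outlet or at the end, in percent of the substrate put in, ochre
- amount of target at the outlet or at the end, in percent of the substrate put in, grey
- amount of target at the outlet or at the end, in percent of the substrate put in, amber
- amount of target at the outlet or at the end, in percent of the substrate put in, green

The delta run stands flat from its first reading at a mean of 21.0% of the substrate, and the readings of the theta run from 2.50 min on average 13.3%, on a fraction 0.489 of the delta charge of coupling partner. The bench rule says that the smaller charge, the limiting reagent, scales the target, which would put the theta run at 10.3%. That rule stops here, since the charges stand in a ratio of 2.05 but the read plateaus in a smaller ratio of 1.58, a miss of 3.1 percentage points against a scatter of 1.5 points per reading. My own reckoning therefore uses the plateau order, the exponent with which the plateau follows the fraction f of the delta charge of coupling partner, the substrate held at 0.050 M: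

n = ln(plateau ratio) / ln(charge ratio) = 0.635

target = 21.0% × f^n

At f = 1 this gives 21.0% for amber, green and ochre after its feed, and it gives the tank no figure. The delta plateau stands by 2.50 min, sooner than the 12.0 min of dosing, so ochre at 7.50 min, with f = 0.625 fed, should hold 15.6%.

The forecast gives ochre 21%, grey 20%, amber 21%, green 21%, and as best none: “No set-up wins, though a dosing benefit remains slightly possible.”

The flasks give ochre 20.4%, grey 18.0%, amber 19.1%, green 19.1%, and as best none, ochre leading amber by 1.3 points, less than the margin of 2 points.

    substrate + coupling partner → intermediate + by-product (k = 0.198 /M/s)
    intermediate ⇌ target (K = 1.40, k = 0.0775 /s)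
    intermediate ⇌ isomer of the product A (K = 2.60, k = 0.0170 /s)
    substrate + target ⇌ idle adduct, settled at all times (K = 21.9 /M)
    target ⇌ isomer of the product B (K = 1.50, k = 0.00158 /s)
    target → over-reaction product (k = 3.94 × 10⁻⁴ /s)

In ochre, free target and isomer of the product B relax with a half-life of 4.39 min, short against the 15 min of the run, and at 15.0 min the forward passing of free target into isomer of the product B runs 4.0 times its passing into over-reaction product. Ochre left to 150 min holds 9.83% target. At 7.50 min ochre holds 15.2% against the 15.6% of the plateau order.

For the neighbour with 0.027 M of coupling partner, f = 0.600 gives 15.2%; that flask, computed, holds 15.5% at 15.0 min.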